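**Two runs.** I count turns. Eta, the flask asked about, and zeta, an earlier run with less initiator, share the same free monomer, protic impurity and temperature.

in all of them: free monomer 0.50 M; temperature 80 °C
- eta: protic impurity 0.15 M; initiator 2.5 mM; the very flask that is asked about, followed so far
- zeta: protic impurity 0.15 M; initiator 1.7 mM; run made earlier
- flask: protic impurity 0.150 M; initiator 2.5 mM; time 2.0 h

| run | time / min | monomer in chains / % |
|---|---|---|
| eta | 5.00 | 19 |
| eta | 15.0 | 27 |
| eta | 25.0 | 25 |
| eta | 40.0 | 27 |
| eta | 60.0 | 22 |
| eta | 80.0 | 24 |
| eta | 90.0 | 27 |
| zeta | 0.417 | 4 |
| zeta | 0.667 | 2 |
| zeta | 0.833 | 3 |
| zeta | 1.33 | 9 |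
| zeta | 2.00 | 12 |
| zeta | 3.00 | 12 |
| zeta | 5.00 | 21 |

(standard deviation of a reading: 2 percentage points)

1. monomer in chains, in percent of the free monomer first charged, at 2.0 h
2. what to do for the largest gain in monomer in chains; "none" if nothing gains more than 2 percentage points (south-west / north-west / west / south / none)
3. monomer in chains present, with what was taken out counted in, in percent of the free monomer first charged, after south-west
4. monomer in chains present, with what was taken out counted in, in percent of the free monomer first charged, after west

- south-west: at 2.0 h take out 90% of the monomer in chains then present, then wait 2.0 h
- north-west: at 2.0 h raise the temperature by 15 K, then wait 2.0 h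
- west: at 2.0 h add free monomer, 50.0% of the amount charged, then wait 2.0 h
- south: change nothing and wait 2.0 h more

- monomer in chains taken out counts as made
- the numbers in the tables scatter with a standard deviation of 2 percentage points
- the earlier runs do not show what temperature does; that part of a forecast is a guess
- additions bring no volume worth counting

**The count.** Eta reads 19% at 5.00 min and zeta 21% at 5.00 min, a gap of 2 percentage points against a scatter of 2 points, so I take eta's reading, spread over that time, as a rough early pace for both, 0.0380 /min of the charge. Held for 2.0 h, that pace would make eta's charge 4.56 times over, and this charge count, the number of times the early pace would make the whole charge, is what I carry. Eta's readings from 15.0 min on average 25.3%, while zeta's last reading comes at a count of 0.190, a smaller share of the charge than that plateau, so I read zeta's last reading as taken still on the rise, with the end of zeta unseen. Eta's count passes one at 26.3 min, yet its chains stay near a quarter of the charge, so I expect the other 74.7% of eta's charge to stand by the asked time in forms nobody read, not as free monomer. My answer for now is therefore the plateau, and an added half charge should split the same way, giving 38.0% after west. The effect of heat stays a guess.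

**The forecast.** It gives 25% for now, 25.5% after south-west and 74% after west, and it chooses west. It reads the plateau as an equilibrium “with free monomer fixed near 0.375 M and chains still active”, which differs from my reading.

**The flask.** It holds 23.2% at the asked time. The best choice is north-west, gaining 22 points, while west gains 14 points and south-west 14 points. The totals are 37.3% after south-west and 37.1% after west.

    initiator → 2 initiating radical (k = 0.00300 /min, Ea = 102 kJ/mol)
    free monomer + initiating radical → growing radical + monomer in chains (k = 1.60 × 10⁶ /M/s, Ea = 17.0 kJ/mol)
    free monomer + growing radical → monomer in chains + growing radical, rate k3*[growing radical]*[free monomer] (k = 66000 /M/s, Ea = 32.0 kJ/mol)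
    2 growing radical → dead chain (k = 4.80 × 10⁸ /M/s, Ea = 14.0 kJ/mol)
    free monomer + monomer in chains → side product (k = 0.0120 /M/min, Ea = 67.0 kJ/mol)
    monomer in chains ⇌ isomer of the product (K = 2.10, k = 0.110 /min, Ea = 98.0 kJ/mol, ΔH = −90.0 kJ/mol)
    protic impurity + free monomer → quenched substrate (k = 0.320 /M/min, Ea = 88.0 kJ/mol)
    (constants at 80 °C)

**Where they part.** The forecast and the flask part on free monomer, the limiting reagent here. In the flask it stands at 1.07% at 60.0 min, a count of 2.28, and at 0% at 120 min, a count of 4.56. The neighbour with 0.037 M of protic impurity keeps the initiator, temperature and time, and if I grant it the same pace, which no reading shows, its count is also 4.56. That neighbour ends with 0.020% of its free monomer left, 60.4% as isomer of the product and 28.8% in chains.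

Readings and results are simulated for substances that don't exist; the scatter is artificial.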